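All runs are calculated from invented constants; noise was put on by code.

Early in the beta and epsilon runs, right-handed product leads: epsilon at 3.00 min reads 8.1 % against 3.6 % of left-handed product, an excess of −38.5 %. But by 15.0 min the two peaks stand level within the scatter, so I expected no excess at the asked time.

in all of them: left-handed substrate 31 mM; right-handed substrate 31 mM
- beta: partner 0.80 equiv (fed, over 2.5 min); free catalyst 0.13 mol%; added ligand 0.30 mM; run made earlier
- epsilon: partner 0.80 equiv (fed, over 2.5 min); free catalyst 0.3 mol%; added ligand 0.30 mM; run made earlier
- gamma: partner 0.80 equiv (fed, over 2.5 min); free catalyst 0.2 mol%; added ligand 0.60 mM; run made earlier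
- flask: partner 0.800 equiv (fed, over 2.5 min); free catalyst 0.2 mol%; added ligand 0.30 mM; time 1.0 h

- beta (time / min: left-handed product / %, right-handed product / %): 3.00: 0.4, 3.8; 10.0: 9.0, 8.6; 15.0: 8.6, 10.4; 25.0: 9.9, 10.1; 40.0: 9.6, 8.4; 50.0: 10.2, 10.4
- epsilon (time / min: left-handed product / %, right-handed product / %): 3.00: 3.6, 8.1; 10.0: 13.0, 11.9; 15.0: 14.3, 12.1; 25.0: 13.2, 14.7; 40.0: 14.5, 12.7; 50.0: 12.5, 15.0
- gamma (time / min: left-handed product / %, right-handed product / %): 10.0: 10.6, 10.5; 20.0: 10.3, 10.7; 30.0: 11.4, 11.5; 40.0: 13.2, 10.5; 50.0: 10.3, 11.4

(each reading ± 1 percentage point)

- free catalyst is single-handed; left-handed substrate and right-handed substrate are mirror images of each other, charged as a racemate, each of them at the stated concentration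
- candidate steps: free catalyst + left-handed substrate <-> catalyst intermediate A; partner -> decomposed reagent; left-handed product <-> right-handed product; free catalyst + right-handed substrate <-> catalyst intermediate B; free catalyst + added ligand <-> idle complex; partner + catalyst intermediate A -> free catalyst + left-handed product; partner + catalyst intermediate B -> free catalyst + right-handed product
- an excess is below zero if the other one leads

- excess of left-handed product over right-handed product in the product at 3.0 min
- excess of left-handed product over right-handed product in the product at 1.0 h
- part of the left-handed substrate and right-handed substrate charged together that has reacted at 1.0 h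

The peaks also stop growing well short of what the partner allows: 40.0 % of the substrates charged, against late totals of 19.5 % in beta and 27.5 % in epsilon. So I took substrate binding as fast and in balance, with bound catalyst steady and proportional to loading. Partner then has two losses, both first order in [partner], and for a modest feed, while bound catalyst stays steady, I took their ratio as constant.

That ratio reads 0.954 in beta and 2.21 in epsilon, which carry this flask's ligand. It rises 2.32 times while the loading rises 2.31 times. Scaled to this flask's loading, it gives the split, partner turned into product per partner decomposed: 1.47. So 59.5 % of the partner should reach product, and I committed to 23.8 % reacted.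

The forecast gave −42 %, 0 % and 23.5 % reacted, holding that “the plateau reflects catalyst turnover competing with that loss”. The flask gives −26.3 %, 0 % and 23.4 % reacted.

    free catalyst + left-handed substrate ⇌ catalyst intermediate A (K = 15.0 L mol⁻¹, k = 619 L mol⁻¹ s⁻¹)
    partner → decomposed reagent (k = 0.00162 s⁻¹)
    left-handed product ⇌ right-handed product (k = 0.00710 s⁻¹)
    free catalyst + right-handed substrate ⇌ catalyst intermediate B (K = 144 L mol⁻¹, k = 3880 L mol⁻¹ s⁻¹)
    free catalyst + added ligand ⇌ idle complex, settled at all times (K = 1300 L mol⁻¹)
    partner + catalyst intermediate A → free catalyst + left-handed product (k = 108 L mol⁻¹ s⁻¹)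
    partner + catalyst intermediate B → free catalyst + right-handed product (k = 42.3 L mol⁻¹ s⁻¹)

At 0.0689 h this flask's partner went into right-handed product 1.1 times as fast as into decomposed reagent, with the route through catalyst intermediate A on top of that, against my split of 1.47. Partner, the limiting reagent, ended at 0 % of its charge against 89 % of left-handed substrate.

In the neighbour flask with 0.200 equiv of partner, the same split gives 5.95 % reacted. That flask gives 5.98 %.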